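**Retrosynthetic overview**

1. Numbering: tetralin C1 (isopropyl), C4 (methyl), C4a/C8a (ring fusion), aromatic ring A = C5–C8; pyranone ring C = O1', C2' (C=O), C3' (aryl), C4' (O), C5' (H), C6' (styryl).
2. Feature used: in acid 21 the atoms O1'–C2'–C3'=C4' are an (E)-2-aryl-3-methoxyacrylic acid whose single C–H bond cis to the carboxyl group is C4'–H, and ring A is hexasubstituted and has no C–H bond. Ring C is therefore closed by carboxylate-directed C4'–H rhodation and annulation with the terminal enyne 24 (bonds C4'–C5' and O1'–C6'); the hindered C8–C3' bond is in place from arylacetate 16 onwards.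
3. Target 26 <= 25 (BBr3: four methyl ethers and the acetal) <= 21 + 24; 21 <= arylacetate 16 by Rieche formylation at C7 (the only free position of ring A), acetalisation, Claisen formylation/O-methylation and saponification.
4. 16 <= phenol 11 <= formylated trans-carvomenthone 4 + ynone 8 (Michael addition, deformylation, aldol condensation, aromatisation). This benzannulation brings in C5–OMe, C6–OH and the two-carbon arm at C8; C1 comes from (S)-carvone and C4 is set by equilibration to the trans ketone.
5. Order of ring formation: saturated ring (chiral pool), ring A (step 4), ring C (step 15). The annulation is run without copper or silver salts (O2 as terminal oxidant) because the alkyne is terminal, and the C7 aldehyde is carried as a 5,5-dimethyl-1,3-dioxane, which should tolerate the free acid.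

Key step: step 15

Remark: the C8–C3' axis is hindered; since the target is given without an axial descriptor, 25 and 26 are taken as rotamer mixtures about this bond and no control of the axis is attempted.

**Route**

Step 1
Reactants: 1 (S)-(+)-carvone
Product: 2 (2S,5S)-2-methyl-5-(propan-2-yl)cyclohexan-1-one (trans-carvomenthone)
Conditions: H2 (1 atm), Pd/C, EtOAc, rt; then NaOMe (cat.), MeOH, rt
Reagents that add atoms: none
Why: Catalytic hydrogenation saturates the enone and the isopropenyl C=C bonds without touching the C5 stereocentre, and methoxide equilibration of the enolisable C2 centre should enrich the diequatorial trans ketone (thermodynamic control of the future C4), the residual cis epimer being removed by chromatography at phenol 11.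

Step 2
Reactants: 2 trans-carvomenthone
Product: 4 (3R,6S)-2-[(Z)-hydroxymethylidene]-6-methyl-3-(propan-2-yl)cyclohexan-1-one, via lithium enolate 3 (not isolated)
Conditions: LiN(iPr)2, THF, −78 °C; then CF3CH2OCHO, −78 °C; 1 M HCl
Reagents that add atoms: 2,2,2-trifluoroethyl formate, O=COCC(F)(F)F
Why: Kinetic deprotonation removes a proton from the CH2 flank (C6) and not from the methyl-bearing C2, and crossed Claisen formylation of this enolate with the activated formate should give the β-keto aldehyde (as its chelated enol) that marks the future C8a as the only nucleophilic carbon, with C2 and C5 unchanged.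

Step 3
Reactants: 5 tert-butyl(but-3-yn-1-yloxy)dimethylsilane; 6 N,2-dimethoxy-N-methylacetamide
Product: 8 6-[(tert-butyldimethylsilyl)oxy]-1-methoxyhex-3-yn-2-one, via lithium acetylide 7 (not isolated)
Conditions: n-BuLi, THF, −78 °C; then 6, −78 → 0 °C; AcOH
Reagents that add atoms: none
Why: Weinreb ketone synthesis: the lithium acetylide adds once to the N-methoxy-N-methylamide and the chelated tetrahedral intermediate releases the ynone only on acidic quench, so that no tertiary alcohol forms.

Step 4
Reactants: 4 hydroxymethylidene ketone; 8 ynone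
Product: 11 (1R,4S)-8-{2-[(tert-butyldimethylsilyl)oxy]ethyl}-5-methoxy-4-methyl-1-(propan-2-yl)-1,2,3,4-tetrahydronaphthalen-6-ol, via Michael adduct 9 (not isolated), via enedione 10 (not isolated)
Conditions: Et3N (0.5 equiv), MeCN, rt; then NaOMe, MeOH, 0 → 50 °C; AcOH
Reagents that add atoms: none
Why: Robinson-type benzannulation: Michael addition of the β-keto aldehyde to the ynone forms C8a–C8, methoxide then removes the formyl group as methyl formate (retro-Claisen), and intramolecular aldol condensation of the methoxymethyl ketone carbon C5 onto the ring carbonyl C4a with dehydration and tautomerisation should give the phenol, C1 staying untouched and C4 keeping the trans relation, which is also the thermodynamically preferred one in the enolisable intermediates.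

Step 5
Reactants: 11 phenol
Product: 12 tert-butyl{2-[(1R,4S)-5,6-dimethoxy-4-methyl-1-(propan-2-yl)-1,2,3,4-tetrahydronaphthalen-8-yl]ethoxy}dimethylsilane
Conditions: MeI, K2CO3, DMF, rt
Reagents that add atoms: iodomethane, CI
Why: Williamson O-methylation of the phenoxide, which masks C6–OH before the oxidation and the Lewis-acid steps.

Step 6
Reactants: 12 silyl ether
Product: 13 2-[(1R,4S)-5,6-dimethoxy-4-methyl-1-(propan-2-yl)-1,2,3,4-tetrahydronaphthalen-8-yl]ethan-1-ol
Conditions: Bu4NF, THF, 0 °C → rt
Reagents that add atoms: none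
Why: Fluoride-induced cleavage of the silyl ether, driven by the Si–F bond, under conditions that leave the aryl ethers alone.

Step 7
Reactants: 13 primary alcohol
Product: 15 2-[(1R,4S)-5,6-dimethoxy-4-methyl-1-(propan-2-yl)-1,2,3,4-tetrahydronaphthalen-8-yl]acetic acid, via arylacetaldehyde 14 (not isolated)
Conditions: TEMPO (cat.), PhI(OAc)2, MeCN/H2O, rt
Reagents that add atoms: water, O
Why: Oxoammonium-mediated (TEMPO/PhI(OAc)2) oxidation of the primary alcohol to the aldehyde and, through its hydrate, to the acid in aqueous MeCN, a mild protocol that should spare the dimethoxyarene and the benzylic C–H bonds.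

Step 8
Reactants: 15 arylacetic acid
Product: 16 methyl 2-[(1R,4S)-5,6-dimethoxy-4-methyl-1-(propan-2-yl)-1,2,3,4-tetrahydronaphthalen-8-yl]acetate
Conditions: MeI, K2CO3, DMF, rt
Reagents that add atoms: iodomethane, CI
Why: SN2 alkylation of the potassium carboxylate gives the methyl ester needed for the Claisen formylation in step 11.

Step 9
Reactants: 16 methyl arylacetate
Product: 17 methyl 2-[(1R,4S)-7-formyl-5,6-dimethoxy-4-methyl-1-(propan-2-yl)-1,2,3,4-tetrahydronaphthalen-8-yl]acetate
Conditions: Cl2CHOMe, TiCl4, CH2Cl2, −78 → 0 °C; H2O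
Reagents that add atoms: dichloromethyl methyl ether, COC(Cl)Cl; water, O
Why: Rieche formylation (Friedel–Crafts reaction of the chloro(methoxy)carbenium ion from Cl2CHOMe and TiCl4): C7 is the only free position of ring A and is activated by the ortho C6 methoxy group, so the site of attack is fixed, and hydrolysis of the α-chloro ether on work-up gives the aldehyde.

Step 10
Reactants: 17 aldehyde ester
Product: 18 methyl 2-[(1R,4S)-7-(5,5-dimethyl-1,3-dioxan-2-yl)-5,6-dimethoxy-4-methyl-1-(propan-2-yl)-1,2,3,4-tetrahydronaphthalen-8-yl]acetate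
Conditions: 2,2-dimethylpropane-1,3-diol, PPTS (cat.), toluene, reflux (Dean–Stark)
Reagents that add atoms: 2,2-dimethylpropane-1,3-diol, OCC(C)(C)CO
Why: Acid-catalysed acetalisation with azeotropic removal of water converts the aldehyde into a 5,5-dimethyl-1,3-dioxane, which is stable to the enolate chemistry of step 11 and, unlike an acyclic acetal, should not be opened by the neighbouring carboxylic acid of 21.

Step 11
Reactants: 18 acetal ester
Product: 20 methyl (E)-2-[(1R,4S)-7-(5,5-dimethyl-1,3-dioxan-2-yl)-5,6-dimethoxy-4-methyl-1-(propan-2-yl)-1,2,3,4-tetrahydronaphthalen-8-yl]-3-methoxyprop-2-enoate, via sodium enolate 19 (not isolated)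
Conditions: NaH, HCO2Me, DMF, 0 °C → rt; then Me2SO4, rt
Reagents that add atoms: methyl formate, COC=O; dimethyl sulfate, COS(=O)(=O)OC
Why: Crossed Claisen formylation of the arylacetate and O-methylation of the resulting sodium enolate is the standard entry to 3-methoxyacrylates and is expected to favour the (E)-isomer (OMe trans to CO2Me, hence C4'–H cis to the carboxyl carbon), any (Z)-isomer being separated by chromatography.

Step 12
Reactants: 20 methyl (E)-3-methoxyacrylate
Product: 21 (E)-2-[(1R,4S)-7-(5,5-dimethyl-1,3-dioxan-2-yl)-5,6-dimethoxy-4-methyl-1-(propan-2-yl)-1,2,3,4-tetrahydronaphthalen-8-yl]-3-methoxyprop-2-enoic acid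
Conditions: LiOH·H2O, THF/MeOH/H2O, 45 °C; AcOH to pH 5, 0 °C
Reagents that add atoms: lithium hydroxide, [Li+].[OH-]
Why: Saponification of the methyl ester with hydroxide followed by buffered acidification, the vinylogous carbonate and the acetal being stable to base, should give the free (E)-acid without isomerisation.

Step 13
Reactants: 22 (E)-3-(4-methoxyphenyl)prop-2-enal
Product: 23 1-[(1E)-4,4-dibromobuta-1,3-dien-1-yl]-4-methoxybenzene
Conditions: CBr4, PPh3, CH2Cl2, 0 °C
Reagents that add atoms: carbon tetrabromide, BrC(Br)(Br)Br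
Why: First stage of the Corey–Fuchs alkyne synthesis: Wittig-type olefination of the aldehyde with the ylide Ph3P=CBr2 formed from PPh3 and CBr4, the (E)-alkene being untouched.

Step 14
Reactants: 23 dibromodiene
Product: 24 1-[(1E)-but-1-en-3-yn-1-yl]-4-methoxybenzene
Conditions: n-BuLi (2.1 equiv), THF, −78 °C; H2O
Reagents that add atoms: none
Why: Second stage of the Corey–Fuchs sequence: bromine–lithium exchange, loss of LiBr and Fritsch–Buttenberg–Wiechell 1,2-shift give the lithium acetylide, which is protonated on work-up to the terminal (E)-enyne.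

Step 15
Reactants: 21 (E)-2-aryl-3-methoxyacrylic acid; 24 terminal (E)-enyne
Product: 25 3-[(1R,4S)-7-(5,5-dimethyl-1,3-dioxan-2-yl)-5,6-dimethoxy-4-methyl-1-(propan-2-yl)-1,2,3,4-tetrahydronaphthalen-8-yl]-4-methoxy-6-[(E)-2-(4-methoxyphenyl)ethenyl]-2H-pyran-2-one
Conditions: [Cp*RhCl2]2 (5 mol %), CsOPiv (0.5 equiv), O2 (1 atm), t-AmOH, 80 °C; 24 added slowly
Reagents that add atoms: none
Why: Proposed new method: pivalate-assisted concerted metalation–deprotonation by Cp*Rh(OPiv)2 (trivalent rhodium, formed from [Cp*RhCl2]2 and CsOPiv) at C4'–H, the only C–H bond cis to the bound carboxylate of 21, should give a five-membered rhodacycle; the terminal alkyne of 24 then inserts into Rh–C4' (bond C4'–C5') and C–O reductive elimination from the seven-membered rhodacycle forms O1'–C6', which closes the six-membered ring C in a formal oxidative [4+2] annulation, O2 returning monovalent rhodium to the trivalent state. The closest known reaction is the [Cp*RhCl2]2-catalysed oxidative annulation of acrylic acids with internal alkynes to 2-pyranones, which has not been shown for a 3-alkoxyacrylic acid or for a terminal 1,3-enyne, although the same cis β-hydrogen of 3-alkoxyacrylic acid derivatives is known to be removed by carboxylate-directed lithiation. The step needs regioselective insertion (styryl at C6', hydrogen at C5'), which should follow from the preference of the alkenyl-substituted alkyne carbon for the position on rhodium, as with 1,3-enynes and with terminal alkynes in related Cp*Rh annulations under internal-oxidant conditions. Copper and silver salts are left out because they would couple the terminal alkyne oxidatively (Glaser–Eglinton) or trap it as an acetylide, and 24 is added slowly to limit its oligomerisation. Site selectivity is secured by the substrate: ring A has no C–H bond, the (E)-geometry places C4'–H beside the carboxylate, and the aryl group points away from the metal, so the hindered C8–C3' bond is not involved; no stereocentre is formed and C1 and C4 are untouched.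

Step 16
Reactants: 25 tetra-O-methyl pyranone acetal
Product: 26 heimiomycin A
Conditions: BBr3 (excess), CH2Cl2, −78 °C → rt; H2O
Reagents that add atoms: water, O
Why: Ether cleavage with BBr3: bromide attacks the boron-activated O–methyl groups of the three aryl ethers and of the vinylogous ester at C4' and the dioxane acetal is opened, and aqueous work-up should hydrolyse the borates and the α-bromo ether to the two phenol groups of ring A, the styryl phenol, the 4-hydroxy-2-pyranone and the C7 aldehyde, the benzylic centres C1 and C4 being unaffected.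

**Compound list**

1 | (S)-(+)-carvone | CC1=CC[C@@H](CC1=O)C(C)=C | starting material
2 | (2S,5S)-2-methyl-5-(propan-2-yl)cyclohexan-1-one (trans-carvomenthone) | CC(C)[C@H]1CC[C@H](C)C(=O)C1 | intermediate
3 | lithium (3R,6S)-6-methyl-3-(propan-2-yl)cyclohex-1-en-1-olate (kinetic enolate of 2) | CC(C)[C@H]1CC[C@H](C)C([O-])=C1.[Li+] | intermediate
4 | (3R,6S)-2-[(Z)-hydroxymethylidene]-6-methyl-3-(propan-2-yl)cyclohexan-1-one | O/C=C1/[C@@H](C(C)C)CC[C@H](C)C1=O | intermediate
5 | tert-butyl(but-3-yn-1-yloxy)dimethylsilane | C#CCCO[Si](C)(C)C(C)(C)C | starting material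
6 | N,2-dimethoxy-N-methylacetamide | COCC(=O)N(C)OC | starting material
7 | lithium acetylide of 5 | [Li+].[C-]#CCCO[Si](C)(C)C(C)(C)C | intermediate
8 | 6-[(tert-butyldimethylsilyl)oxy]-1-methoxyhex-3-yn-2-one | COCC(=O)C#CCCO[Si](C)(C)C(C)(C)C | intermediate
9 | (3S,6R)-1-{6-[(tert-butyldimethylsilyl)oxy]-1-methoxy-2-oxohex-3-en-4-yl}-3-methyl-2-oxo-6-(propan-2-yl)cyclohexane-1-carbaldehyde (mixture at C1 and of alkene isomers) | CC(C)[C@H]1CC[C@H](C)C(=O)C1(C=O)C(CCO[Si](C)(C)C(C)(C)C)=CC(=O)COC | intermediate
10 | (3R,6S)-2-{6-[(tert-butyldimethylsilyl)oxy]-1-methoxy-2-oxohex-3-en-4-yl}-6-methyl-3-(propan-2-yl)cyclohexan-1-one (mixture at C2 and of alkene isomers) | CC(C)[C@H]1CC[C@H](C)C(=O)C1C(CCO[Si](C)(C)C(C)(C)C)=CC(=O)COC | intermediate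
11 | (1R,4S)-8-{2-[(tert-butyldimethylsilyl)oxy]ethyl}-5-methoxy-4-methyl-1-(propan-2-yl)-1,2,3,4-tetrahydronaphthalen-6-ol | CC(C)[C@H]1CC[C@H](C)c2c(OC)c(O)cc(CCO[Si](C)(C)C(C)(C)C)c21 | intermediate
12 | tert-butyl{2-[(1R,4S)-5,6-dimethoxy-4-methyl-1-(propan-2-yl)-1,2,3,4-tetrahydronaphthalen-8-yl]ethoxy}dimethylsilane | CC(C)[C@H]1CC[C@H](C)c2c(OC)c(OC)cc(CCO[Si](C)(C)C(C)(C)C)c21 | intermediate
13 | 2-[(1R,4S)-5,6-dimethoxy-4-methyl-1-(propan-2-yl)-1,2,3,4-tetrahydronaphthalen-8-yl]ethan-1-ol | CC(C)[C@H]1CC[C@H](C)c2c(OC)c(OC)cc(CCO)c21 | intermediate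
14 | 2-[(1R,4S)-5,6-dimethoxy-4-methyl-1-(propan-2-yl)-1,2,3,4-tetrahydronaphthalen-8-yl]acetaldehyde | CC(C)[C@H]1CC[C@H](C)c2c(OC)c(OC)cc(CC=O)c21 | intermediate
15 | 2-[(1R,4S)-5,6-dimethoxy-4-methyl-1-(propan-2-yl)-1,2,3,4-tetrahydronaphthalen-8-yl]acetic acid | CC(C)[C@H]1CC[C@H](C)c2c(OC)c(OC)cc(CC(=O)O)c21 | intermediate
16 | methyl 2-[(1R,4S)-5,6-dimethoxy-4-methyl-1-(propan-2-yl)-1,2,3,4-tetrahydronaphthalen-8-yl]acetate | CC(C)[C@H]1CC[C@H](C)c2c(OC)c(OC)cc(CC(=O)OC)c21 | intermediate
17 | methyl 2-[(1R,4S)-7-formyl-5,6-dimethoxy-4-methyl-1-(propan-2-yl)-1,2,3,4-tetrahydronaphthalen-8-yl]acetate | CC(C)[C@H]1CC[C@H](C)c2c(OC)c(OC)c(C=O)c(CC(=O)OC)c21 | intermediate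
18 | methyl 2-[(1R,4S)-7-(5,5-dimethyl-1,3-dioxan-2-yl)-5,6-dimethoxy-4-methyl-1-(propan-2-yl)-1,2,3,4-tetrahydronaphthalen-8-yl]acetate | CC(C)[C@H]1CC[C@H](C)c2c(OC)c(OC)c(C3OCC(C)(C)CO3)c(CC(=O)OC)c21 | intermediate
19 | sodium enolate of the α-formyl derivative of 18 (sodium 2-aryl-3-methoxy-3-oxoprop-1-en-1-olate, aryl as in 18) | CC(C)[C@H]1CC[C@H](C)c2c(OC)c(OC)c(C3OCC(C)(C)CO3)c(C(C(=O)OC)=C[O-])c21.[Na+] | intermediate
20 | methyl (E)-2-[(1R,4S)-7-(5,5-dimethyl-1,3-dioxan-2-yl)-5,6-dimethoxy-4-methyl-1-(propan-2-yl)-1,2,3,4-tetrahydronaphthalen-8-yl]-3-methoxyprop-2-enoate | CC(C)[C@H]1CC[C@H](C)c2c(OC)c(OC)c(C3OCC(C)(C)CO3)c(/C(C(=O)OC)=C\OC)c21 | intermediate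
21 | (E)-2-[(1R,4S)-7-(5,5-dimethyl-1,3-dioxan-2-yl)-5,6-dimethoxy-4-methyl-1-(propan-2-yl)-1,2,3,4-tetrahydronaphthalen-8-yl]-3-methoxyprop-2-enoic acid | CC(C)[C@H]1CC[C@H](C)c2c(OC)c(OC)c(C3OCC(C)(C)CO3)c(/C(C(=O)O)=C\OC)c21 | intermediate
22 | (E)-3-(4-methoxyphenyl)prop-2-enal | COc1ccc(/C=C/C=O)cc1 | starting material
23 | 1-[(1E)-4,4-dibromobuta-1,3-dien-1-yl]-4-methoxybenzene | COc1ccc(/C=C/C=C(Br)Br)cc1 | intermediate
24 | 1-[(1E)-but-1-en-3-yn-1-yl]-4-methoxybenzene | C#C/C=C/c1ccc(OC)cc1 | intermediate
25 | 3-[(1R,4S)-7-(5,5-dimethyl-1,3-dioxan-2-yl)-5,6-dimethoxy-4-methyl-1-(propan-2-yl)-1,2,3,4-tetrahydronaphthalen-8-yl]-4-methoxy-6-[(E)-2-(4-methoxyphenyl)ethenyl]-2H-pyran-2-one | CC(C)[C@H]1CC[C@H](C)c2c(OC)c(OC)c(C3OCC(C)(C)CO3)c(-c3c(OC)cc(/C=C/c4ccc(OC)cc4)oc3=O)c21 | intermediate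
26 | heimiomycin A | CC(C)[C@H]1CC[C@H](C)c2c(O)c(O)c(C=O)c(-c3c(O)cc(/C=C/c4ccc(O)cc4)oc3=O)c21 | target

**Step count**

Total: 16 steps. Longest linear sequence: 13 steps from (S)-carvone (steps 1, 2, 4 to 12, 15, 16).

**Steps most likely to fail**

Step 15. The catalyst may not turn over, because monovalent rhodium can stay bound to the diene of the pyranone and be reoxidised only slowly by O2. The terminal enyne may oligomerise through a rhodium acetylide, or the carboxylate may add across the alkyne. The free acid may lose its enol ether by hydrolysis and then decarboxylate, or metalation at the alkoxy-substituted vinylic carbon may not occur at all.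
Fallback: it sets out from ester 18 and comes back at target 26. The lithium enolate of 18 (LiN(SiMe3)2, THF, −78 °C) is C-acetylated with 1-acetylimidazole in a crossed Claisen condensation to the methyl 2-aryl-3-oxobutanoate F1. Its dianion (NaH, then n-BuLi, THF, 0 °C) is acylated at the terminal carbon by (E)-N-methoxy-3-(4-methoxyphenyl)-N-methylprop-2-enamide F2, made from commercial 4-methoxycinnamic acid, carbonyldiimidazole and MeNHOMe·HCl, to give the 3,5-dioxo ester F3. DBU in refluxing toluene lactonises this with loss of methanol to the 3-aryl-4-hydroxy-6-styryl-2-pyranone F4, the classical polyketide-type pyranone synthesis. BBr3 under the conditions of step 16 then removes the three aryl methyl ethers and the acetal and gives 26.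

Step 4. Carbon–carbon bond formation at the hindered carbon next to the isopropyl-bearing centre may be slow, since a quaternary centre is formed on a β-substituted ynone. O-alkylation of the enol and base-induced isomerisation or oligomerisation of the ynone may compete, and the methoxide stage may partly epimerise C4.
Fallback: it sets out from ketone 2 and ynone 8 and comes back at phenol 11. Ynone 8 is hydrochlorinated (LiCl, AcOH, MeCN, rt) to (Z)-6-[(tert-butyldimethylsilyl)oxy]-4-chloro-1-methoxyhex-3-en-2-one F5. The kinetic lithium enolate 3 of ketone 2, without a formyl group, is added to it (THF, −78 → 0 °C); conjugate addition and loss of chloride form a tertiary instead of a quaternary centre and give enedione 10, now isolated. NaOMe in MeOH then closes and aromatises ring A to 11.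

Step 16. Cleavage of the vinylogous methyl ester at C4' may lag behind that of the aryl ethers, so that the freed catechol aldehyde and the styrylpyranone are exposed for long to BBr3 and HBr (addition to the alkene, condensation at the aldehyde, oxidation of the catechol on work-up).
Fallback: it sets out from sodium enolate 19 and comes back at target 26. The enolate is O-benzylated (BnBr, DMF, rt) instead of methylated to the methyl (E)-2-aryl-3-(benzyloxy)prop-2-enoate F6. Saponification as in step 12 gives the (E)-3-(benzyloxy)acrylic acid F7, and annulation with enyne 24 under the conditions of step 15 gives the 4-(benzyloxy)-2-pyranone F8. Its benzyl vinylogous ester is cleaved by BBr3 well below the temperature needed for the three aryl methyl ethers, so that a shorter treatment (−78 → 0 °C) should suffice to reach 26.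

Further compounds
F1 | step 15 | methyl 2-[(1R,4S)-7-(5,5-dimethyl-1,3-dioxan-2-yl)-5,6-dimethoxy-4-methyl-1-(propan-2-yl)-1,2,3,4-tetrahydronaphthalen-8-yl]-3-oxobutanoate | CC(C)[C@H]1CC[C@H](C)c2c(OC)c(OC)c(C3OCC(C)(C)CO3)c(C(C(C)=O)C(=O)OC)c21
F2 | step 15 | (E)-N-methoxy-3-(4-methoxyphenyl)-N-methylprop-2-enamide | COc1ccc(/C=C/C(=O)N(C)OC)cc1
F3 | step 15 | methyl (E)-2-[(1R,4S)-7-(5,5-dimethyl-1,3-dioxan-2-yl)-5,6-dimethoxy-4-methyl-1-(propan-2-yl)-1,2,3,4-tetrahydronaphthalen-8-yl]-7-(4-methoxyphenyl)-3,5-dioxohept-6-enoate | CC(C)[C@H]1CC[C@H](C)c2c(OC)c(OC)c(C3OCC(C)(C)CO3)c(C(C(=O)OC)C(=O)CC(=O)/C=C/c3ccc(OC)cc3)c21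
F4 | step 15 | 3-[(1R,4S)-7-(5,5-dimethyl-1,3-dioxan-2-yl)-5,6-dimethoxy-4-methyl-1-(propan-2-yl)-1,2,3,4-tetrahydronaphthalen-8-yl]-4-hydroxy-6-[(E)-2-(4-methoxyphenyl)ethenyl]-2H-pyran-2-one | CC(C)[C@H]1CC[C@H](C)c2c(OC)c(OC)c(C3OCC(C)(C)CO3)c(-c3c(O)cc(/C=C/c4ccc(OC)cc4)oc3=O)c21
F5 | step 4 | (Z)-6-[(tert-butyldimethylsilyl)oxy]-4-chloro-1-methoxyhex-3-en-2-one | COCC(=O)/C=C(\Cl)CCO[Si](C)(C)C(C)(C)C
F6 | step 16 | methyl (E)-3-(benzyloxy)-2-[(1R,4S)-7-(5,5-dimethyl-1,3-dioxan-2-yl)-5,6-dimethoxy-4-methyl-1-(propan-2-yl)-1,2,3,4-tetrahydronaphthalen-8-yl]prop-2-enoate | CC(C)[C@H]1CC[C@H](C)c2c(OC)c(OC)c(C3OCC(C)(C)CO3)c(/C(C(=O)OC)=C\OCc3ccccc3)c21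
F7 | step 16 | (E)-3-(benzyloxy)-2-[(1R,4S)-7-(5,5-dimethyl-1,3-dioxan-2-yl)-5,6-dimethoxy-4-methyl-1-(propan-2-yl)-1,2,3,4-tetrahydronaphthalen-8-yl]prop-2-enoic acid | CC(C)[C@H]1CC[C@H](C)c2c(OC)c(OC)c(C3OCC(C)(C)CO3)c(/C(C(=O)O)=C\OCc3ccccc3)c21
F8 | step 16 | 4-(benzyloxy)-3-[(1R,4S)-7-(5,5-dimethyl-1,3-dioxan-2-yl)-5,6-dimethoxy-4-methyl-1-(propan-2-yl)-1,2,3,4-tetrahydronaphthalen-8-yl]-6-[(E)-2-(4-methoxyphenyl)ethenyl]-2H-pyran-2-one | CC(C)[C@H]1CC[C@H](C)c2c(OC)c(OC)c(C3OCC(C)(C)CO3)c(-c3c(OCc4ccccc4)cc(/C=C/c4ccc(OC)cc4)oc3=O)c21
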